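**Retrosynthetic overview** (side chain numbered C1', on coumarin C3, to C12'; the carbinol is C5')
- C1'–C2' (sp3–sp2), last step: blue-light Ni/Ir decarboxylative coupling of an (E)-alkenyl iodide (C2'–C12', carrying the carbinol) with (4-hydroxycoumarin-3-yl)acetic acid.
- C2'=C3' (E) and the C3' methyl: Zr-catalysed methylalumination/iodination of a homopropargylic alcohol. C3'–C4': acetylide opening of a terminal vinyl epoxide at CH2.
- C6'=C7' (E): two sequential Pd couplings on a gem-dichloroalkene (homoprenyl enters trans, then methyl cis).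
- C5' (R): bought as C2 of (R)-glyceraldehyde acetonide; its C–O and C–H bonds are never broken.
- Rings: none is built. The coumarin bicycle comes intact from 4-hydroxycoumarin; the dioxolane of the starting aldehyde is only removed and the epoxide is transient.

Assumption: aldehyde 1 is bought as the commercial (R)-enantiomer (derived from D-mannitol) and distilled just before use.

**Step 1**
Reactants: 1 (R)-2,2-dimethyl-1,3-dioxolane-4-carbaldehyde
Product: 2 (S)-4-(2,2-dichlorovinyl)-2,2-dimethyl-1,3-dioxolane
Conditions: BrCCl3 (1.5 equiv), PPh3 (3 equiv), CH2Cl2, 0 → 23 °C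
Reagents that add atoms: bromotrichloromethane, BrC(Cl)(Cl)Cl
Why: Ramirez/Corey–Fuchs-type gem-dichloro-olefination (Wittig reaction of Ph3P=CCl2 made in situ) is mild enough not to epimerise the α-alkoxy aldehyde, so the bought stereocentre is carried over unchanged (the descriptor becomes S only because the CIP ranking changes).

**Step 2**
Reactants: 2 (S)-4-(2,2-dichlorovinyl)-2,2-dimethyl-1,3-dioxolane; 3 5-bromo-2-methylpent-2-ene
Product: 5 (S)-4-[(E)-2,6-dimethylhepta-1,5-dien-1-yl]-2,2-dimethyl-1,3-dioxolane, via chloroalkene 4 (not isolated)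
Conditions: 3, Zn dust, I2 (5 mol %), DMA, 80 °C (gives RZnBr); then 2, PdCl2(DPEphos) (3 mol %), THF, 23 °C; then Pd(P(t-Bu)3)2 (4 mol %), Me2Zn (2 equiv), THF, 60 °C
Reagents that add atoms: dimethylzinc, C[Zn]C
Why: Negishi tandem cross-coupling of a 1,1-dichloroalkene, in which the alkylzinc replaces only the less hindered chloride trans to the dioxolane and Pd(P(t-Bu)3)2/Me2Zn then replaces the remaining cis chloride with retention, fixing the 6'E trisubstituted alkene without touching the stereocentre.

**Step 3**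
Reactants: 5 (S)-4-[(E)-2,6-dimethylhepta-1,5-dien-1-yl]-2,2-dimethyl-1,3-dioxolane
Product: 6 (2S,3E)-4,8-dimethylnona-3,7-diene-1,2-diol
Conditions: AcOH/H2O (4:1), 35 °C
Reagents that add atoms: none
Why: Mild acid hydrolysis of the isopropylidene acetal frees the 1,2-diol; no bond at the stereocentre is broken and the conditions are too weak to ionise the allylic C–O bond.

**Step 4**
Reactants: 6 (2S,3E)-4,8-dimethylnona-3,7-diene-1,2-diol
Product: 9 (R,E)-6,10-dimethylundeca-5,9-dien-1-yn-4-ol, via monotosylate 7 (not isolated), via vinyl epoxide 8 (not isolated)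
Conditions: NaH (2.1 equiv), 1-(p-tolylsulfonyl)imidazole (1.05 equiv), THF, 0 → 23 °C; then LiC≡CH·H2NCH2CH2NH2 (2.5 equiv), DMSO, 23 °C; then H2O
Reagents that add atoms: lithium acetylide (ethylenediamine complex), [Li]C#C
Why: One-pot Fraser-Reid epoxide synthesis (the primary alkoxide is sulfonylated selectively and the secondary alkoxide closes the ring with retention at the carbinol carbon) followed by SN2 opening of the epoxide CH2 by lithium acetylide in DMSO, so the stereocentre is neither made nor broken.

**Step 5**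
Reactants: 9 (R,E)-6,10-dimethylundeca-5,9-dien-1-yn-4-ol
Product: 11 (R,1E,5E)-1-iodo-2,6,10-trimethylundeca-1,5,9-trien-4-ol, via alkenylalane 10 (not isolated)
Conditions: AlMe3 (3.5 equiv), Cp2ZrCl2 (0.25 equiv), CH2Cl2, 0 → 23 °C; then I2 (1.2 equiv), THF, −30 °C; then H2O, aq. Na2S2O3
Reagents that add atoms: trimethylaluminium, C[Al](C)C; iodine, [I][I]
Why: Negishi zirconium-catalysed methylalumination adds Me and Al syn across the terminal alkyne with Me on the internal carbon, and iodinolysis of the C–Al bond with retention gives the (E)-alkenyl iodide (the 2'E geometry), the hydroxyl being masked in situ as its aluminium alkoxide.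

**Step 6**
Reactants: 12 4-hydroxycoumarin; 13 glyoxylic acid monohydrate
Product: 15 2-(4-hydroxy-2-oxo-2H-chromen-3-yl)acetic acid, via alkylidene acid 14 (not isolated)
Conditions: diethyl 2,6-dimethyl-1,4-dihydropyridine-3,5-dicarboxylate (Hantzsch ester, 1.1 equiv), EtOH, 50 °C
Reagents that add atoms: none
Why: Three-component reductive alkylation, in which Knoevenagel condensation at the acidic C3–H of 4-hydroxycoumarin is followed at once by conjugate transfer hydrogenation of the alkylidene dione by the Hantzsch ester, which outruns the second Michael addition that would give a bis-coumarin.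

**Step 7**
Reactants: 11 (R,1E,5E)-1-iodo-2,6,10-trimethylundeca-1,5,9-trien-4-ol; 15 2-(4-hydroxy-2-oxo-2H-chromen-3-yl)acetic acid
Product: 16 4-hydroxy-3-[(2E,5R,6E)-5-hydroxy-3,7,11-trimethyldodeca-2,6,10-trien-1-yl]-2H-chromen-2-one (target)
Conditions: 15 (1.5 equiv), Ir[dF(CF3)ppy]2(dtbbpy)PF6 (2 mol %), NiCl2·DME (10 mol %), dtbbpy (12 mol %), Cs2CO3 (3 equiv), degassed DMSO, 450 nm LEDs, 25 °C; then pH 4 buffer
Reagents that add atoms: none
Why: Proposed new method: a light-driven Ni/Ir decarboxylative C(sp3)–C(sp2) coupling of an unprotected, enol-bearing heteroarylacetic acid with an unactivated 2,2-dialkyl alkenyl iodide, in which the excited iridium photocatalyst oxidises the dianion of 15 (at the carboxylate or, by relay, at the enolate), loss of CO2 gives the allyl-type stabilised radical •CH2–C3 (the radical anion of 3-methylenechromane-2,4-dione), this radical is captured by the divalent alkenylnickel iodide formed by oxidative addition of 11 to zerovalent nickel with retention of the E geometry, and reductive elimination from trivalent nickel forms the C1'–C2' bond while the reduced photocatalyst returns monovalent nickel to zerovalent nickel; the closest known reaction type is the metallaphotoredox decarboxylative vinylation and arylation of α-oxy, α-amino and arylacetic acids, and no stereocentre is formed or touched.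

**Compound list**
1 | (R)-2,2-dimethyl-1,3-dioxolane-4-carbaldehyde | O=C[C@H]1COC(C)(C)O1 | starting material
2 | (S)-4-(2,2-dichlorovinyl)-2,2-dimethyl-1,3-dioxolane | ClC(Cl)=C[C@H]1COC(C)(C)O1 | intermediate
3 | 5-bromo-2-methylpent-2-ene | CC(C)=CCCBr | starting material
4 | (S)-4-[(Z)-2-chloro-6-methylhepta-1,5-dien-1-yl]-2,2-dimethyl-1,3-dioxolane | CC(C)=CCC/C(Cl)=C/[C@H]1COC(C)(C)O1 | intermediate
5 | (S)-4-[(E)-2,6-dimethylhepta-1,5-dien-1-yl]-2,2-dimethyl-1,3-dioxolane | CC(C)=CCC/C(C)=C/[C@H]1COC(C)(C)O1 | intermediate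
6 | (2S,3E)-4,8-dimethylnona-3,7-diene-1,2-diol | CC(C)=CCC/C(C)=C/[C@H](O)CO | intermediate
7 | (2S,3E)-2-hydroxy-4,8-dimethylnona-3,7-dien-1-yl 4-methylbenzenesulfonate | CC(C)=CCC/C(C)=C/[C@H](O)COS(=O)(=O)c1ccc(C)cc1 | intermediate
8 | (S)-2-[(E)-2,6-dimethylhepta-1,5-dien-1-yl]oxirane | CC(C)=CCC/C(C)=C/[C@H]1CO1 | intermediate
9 | (R,E)-6,10-dimethylundeca-5,9-dien-1-yn-4-ol | CC(C)=CCC/C(C)=C/[C@H](O)CC#C | intermediate
10 | [(1E,4R,5E)-4-(dimethylalumanyloxy)-2,6,10-trimethylundeca-1,5,9-trien-1-yl]dimethylalane | CC(C)=CCC/C(C)=C/[C@H](O[Al](C)C)C/C(C)=C/[Al](C)C | intermediate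
11 | (R,1E,5E)-1-iodo-2,6,10-trimethylundeca-1,5,9-trien-4-ol | CC(C)=CCC/C(C)=C/[C@H](O)C/C(C)=C/I | intermediate
12 | 4-hydroxycoumarin | O=c1cc(O)c2ccccc2o1 | starting material
13 | glyoxylic acid monohydrate (2,2-dihydroxyacetic acid) | OC(O)C(=O)O | starting material
14 | 2-(2,4-dioxochroman-3-ylidene)acetic acid | O=C(O)C=C1C(=O)Oc2ccccc2C1=O | intermediate
15 | 2-(4-hydroxy-2-oxo-2H-chromen-3-yl)acetic acid | O=C(O)Cc1c(O)c2ccccc2oc1=O | intermediate
16 | 4-hydroxy-3-[(2E,5R,6E)-5-hydroxy-3,7,11-trimethyldodeca-2,6,10-trien-1-yl]-2H-chromen-2-one | CC(C)=CCC/C(C)=C/[C@H](O)C/C(C)=C/Cc1c(O)c2ccccc2oc1=O | target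

**Step count**
Total: 7 steps. Longest linear sequence: 6 steps (steps 1, 2, 3, 4, 5 and 7); step 6 is a one-step side branch.

**The three steps most likely to fail**

Step 7 (the proposed new coupling). Likely failure modes are unproductive oxidation of the coumarin enolate, nickel-mediated O-alkenylation of the carboxylate or enol, and dimerisation of the coumarinylmethyl radical. The fallback uses known chemistry, makes the C3–C1' bond instead, sets out from 9 and comes back to the route at 16. Methylalumination of 9 as in step 5 gives alane 10, which is treated with n-BuLi and then paraformaldehyde (THF, 0 °C) instead of iodine to give (2E,5R,6E)-3,7,11-trimethyldodeca-2,6,10-triene-1,5-diol F1. ClCO2Me (1.05 equiv) and pyridine in CH2Cl2 at −40 °C acylate only the primary allylic hydroxyl and give (2E,5R,6E)-5-hydroxy-3,7,11-trimethyldodeca-2,6,10-trien-1-yl methyl carbonate F2. Pd(PPh3)4 (5 mol %) in THF at 23 °C then joins F2 to C3 of 4-hydroxycoumarin 12 (2 equiv) in a Tsuji–Trost allylation through the allyl complex of divalent palladium, with attack at the unsubstituted terminus and the E geometry kept, giving 16. Compound 15 and step 6 are then not needed.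

Step 4 (one-pot epoxide formation and acetylide opening). The acetylide may attack the allylic carbon or the alkene terminus of vinyl epoxide 8, or the base may isomerise 8. The fallback avoids any epoxide, sets out from 6 and comes back at 9. TsCl, Bu2SnO (2 mol %) and Et3N in CH2Cl2 at 0 °C give the primary tosylate 7, now isolated. TBSOTf and 2,6-lutidine in CH2Cl2 at −78 °C give (2S,3E)-2-[(tert-butyldimethylsilyl)oxy]-4,8-dimethylnona-3,7-dien-1-yl 4-methylbenzenesulfonate F3. LiC≡CH·H2NCH2CH2NH2 in DMSO at 23 °C displaces the primary tosylate directly and gives tert-butyl{[(R,E)-6,10-dimethylundeca-5,9-dien-1-yn-4-yl]oxy}dimethylsilane F4. Bu4NF in THF removes the silyl group and gives 9.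

Step 2 (tandem coupling on the dichloroalkene). The first coupling may be incompletely trans-selective or may over-alkylate in the one-pot mode. The fallback builds the alkene by alkyne hydrometalation, sets out from 2 and comes back at 5. n-BuLi (2.2 equiv) in THF at −78 → 0 °C, then MeI, gives (S)-2,2-dimethyl-4-(prop-1-yn-1-yl)-1,3-dioxolane F5. Cp2Zr(H)Cl (2 equiv, THF, 40 °C, equilibrating to the alkenylzirconium at the methyl-bearing carbon) followed by iodine gives (S)-4-[(E)-2-iodoprop-1-en-1-yl]-2,2-dimethyl-1,3-dioxolane F6. Negishi coupling of F6 with the zinc reagent made from 3 (Pd(PPh3)4, THF, 40 °C) gives 5 with retention.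

**Further compounds**
F1 | step 7 | (2E,5R,6E)-3,7,11-trimethyldodeca-2,6,10-triene-1,5-diol | CC(C)=CCC/C(C)=C/[C@H](O)C/C(C)=C/CO
F2 | step 7 | (2E,5R,6E)-5-hydroxy-3,7,11-trimethyldodeca-2,6,10-trien-1-yl methyl carbonate | CC(C)=CCC/C(C)=C/[C@H](O)C/C(C)=C/COC(=O)OC
F3 | step 4 | (2S,3E)-2-[(tert-butyldimethylsilyl)oxy]-4,8-dimethylnona-3,7-dien-1-yl 4-methylbenzenesulfonate | CC(C)=CCC/C(C)=C/[C@H](O[Si](C)(C)C(C)(C)C)COS(=O)(=O)c1ccc(C)cc1
F4 | step 4 | tert-butyl{[(R,E)-6,10-dimethylundeca-5,9-dien-1-yn-4-yl]oxy}dimethylsilane | CC(C)=CCC/C(C)=C/[C@H](O[Si](C)(C)C(C)(C)C)CC#C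
F5 | step 2 | (S)-2,2-dimethyl-4-(prop-1-yn-1-yl)-1,3-dioxolane | CC#C[C@H]1COC(C)(C)O1
F6 | step 2 | (S)-4-[(E)-2-iodoprop-1-en-1-yl]-2,2-dimethyl-1,3-dioxolane | I/C(C)=C/[C@H]1COC(C)(C)O1
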